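**Plan**
1. Cuts: the C6–H of ring A (central ring: C1 CH2CH2Ar, C2 and C4 4-hydroxybenzyl, C3 OMe, C5 OH, C6 H) is traced back to a C6–CO2H that leaves as CO2. Ring A is then opened at C1–C2 and C5–C6.
2. Enabling feature: C2, C3, C4 and C5 of ring A, with both 4-hydroxybenzyl groups, are the gamma, keto, alpha and ester carbons of the Claisen dimer of a 3-(4-hydroxyphenyl)propanoate. C1 and C6 are the alkyne carbons of a 5-arylpent-2-ynoate.
3. Forward, fragment 1: benzylation, Claisen self-condensation, enol ether formation and O-silylation give a 1,3-dimethoxy-1-silyloxy diene. Fragment 2: benzylation, partial reduction, alkyne homologation and carboxylation give the benzyl ynoate.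
4. Ring A is the only ring made. It arises in one (4+2) cycloaddition–aromatisation of the two fragments; the three outer arenes are bought.
5. Hydrogenolysis of all four benzyl groups and thermal decarboxylation end the route.
6. Stereochemistry: the target has no stereocentre and no stereogenic double bond. Every transient stereocentre or alkene geometry is erased when ring A becomes aromatic.

Key step: step 9

Assumption: the keto ester is handled as the racemate, and the enol ether and the diene as mixtures of double-bond isomers, because this information is lost on aromatisation.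

**Step 1**
Reactants: 1 methyl 3-(4-hydroxyphenyl)propanoate
Product: 2 methyl 3-(4-benzyloxyphenyl)propanoate
Conditions: BnBr, K2CO3, acetone, reflux
Reagents that add atoms: benzyl bromide, BrCc1ccccc1
Why: Williamson ether synthesis, in which the phenoxide formed by K2CO3 displaces bromide by SN2 while the methyl ester is inert to the weak base.

**Step 2**
Reactants: 2 methyl 3-(4-benzyloxyphenyl)propanoate (two molecules)
Product: 4 methyl 2-(4-benzyloxybenzyl)-5-(4-benzyloxyphenyl)-3-oxopentanoate (racemic), via sodium enolate 3 (not isolated)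
Conditions: NaH (0.6 equiv per mol of 2), cat. MeOH, THF, reflux; then 1 M HCl, 0 °C
Reagents that add atoms: none
Why: Claisen self-condensation, in which the ester enolate acylates a second molecule of 2 and deprotonation of the product to enolate 3 pulls the equilibrium over; the alpha stereocentre is racemic and disappears in step 3.

**Step 3**
Reactants: 4 methyl 2-(4-benzyloxybenzyl)-5-(4-benzyloxyphenyl)-3-oxopentanoate
Product: 6 methyl 2-(4-benzyloxybenzyl)-5-(4-benzyloxyphenyl)-3-methoxypent-2-enoate (E/Z mixture), via dimethyl ketal 5 (not isolated)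
Conditions: HC(OMe)3 (5 equiv), cat. H2SO4, MeOH, reflux; Et3N quench
Reagents that add atoms: trimethyl orthoformate, COC(OC)OC
Why: Acid-catalysed ketalisation by the orthoester followed by loss of methanol is the standard enol ether synthesis for 2-alkyl-3-oxo esters, and it avoids the C-methylation that alkylation under basic conditions risks.

**Step 4**
Reactants: 6 methyl 2-(4-benzyloxybenzyl)-5-(4-benzyloxyphenyl)-3-methoxypent-2-enoate
Product: 8 2-(4-benzyloxybenzyl)-5-(4-benzyloxyphenyl)-1,3-dimethoxy-1-(trimethylsilyloxy)penta-1,3-diene (mixture of double-bond isomers), via lithium dienolate 7 (not isolated)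
Conditions: LiN(i-Pr)2 (1.1 equiv), THF, −78 °C; Me3SiCl, −78 °C to rt; pentane, filtration under Ar, used at once
Reagents that add atoms: chlorotrimethylsilane, C[Si](C)(C)Cl
Why: Kinetic gamma-deprotonation of a beta-alkoxy enoate gives extended enolate 7, which Me3SiCl traps on oxygen (the usual preparation of vinylogous silyl ketene acetals); the benzylic CH2 on the alpha carbon does not compete because its anion cannot delocalise into the ester.

**Step 5**
Reactants: 9 3-(3-hydroxyphenyl)propanoic acid
Product: 10 benzyl 3-(3-benzyloxyphenyl)propanoate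
Conditions: BnBr (2.3 equiv), K2CO3, DMF, 50 °C
Reagents that add atoms: benzyl bromide, BrCc1ccccc1
Why: Double SN2 O-alkylation (Williamson etherification of the phenoxide and esterification of the carboxylate) needs no selectivity, because the benzyl ester serves step 6 as well as any other ester.

**Step 6**
Reactants: 10 benzyl 3-(3-benzyloxyphenyl)propanoate
Product: 12 3-(3-benzyloxyphenyl)propanal, via aluminium hemiacetal 11 (not isolated)
Conditions: i-Bu2AlH (1.05 equiv), CH2Cl2, −78 °C; MeOH, then aq. potassium sodium tartrate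
Reagents that add atoms: none
Why: Partial ester reduction with one equivalent of i-Bu2AlH, in which hemiacetal 11 does not collapse at −78 °C, so the aldehyde appears only on hydrolysis and is not reduced further.

**Step 7**
Reactants: 12 3-(3-benzyloxyphenyl)propanal
Product: 13 4-(3-benzyloxyphenyl)but-1-yne
Conditions: MeC(O)C(N2)P(O)(OMe)2, K2CO3, MeOH, 0 °C to rt
Reagents that add atoms: dimethyl (1-diazo-2-oxopropyl)phosphonate, COP(=O)(OC)C(=[N+]=[N-])C(C)=O
Why: The Ohira–Bestmann variant of the Seyferth–Gilbert homologation turns enolisable aliphatic aldehydes into terminal alkynes under mild K2CO3/MeOH conditions that leave the aryl benzyl ether alone.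

**Step 8**
Reactants: 13 4-(3-benzyloxyphenyl)but-1-yne; 14 benzyl chloroformate
Product: 16 benzyl 5-(3-benzyloxyphenyl)pent-2-ynoate, via lithium acetylide 15 (not isolated)
Conditions: n-BuLi (1.0 equiv), THF, −78 °C; cannulation into 14 (1.5 equiv), THF, −78 °C to 0 °C
Reagents that add atoms: none
Why: Deprotonation of the terminal alkyne and C-acylation of acetylide 15 by a chloroformate is the standard alkynoate synthesis, and inverse addition into excess 14 suppresses a second addition.

**Step 9**
Reactants: 8 2-(4-benzyloxybenzyl)-5-(4-benzyloxyphenyl)-1,3-dimethoxy-1-(trimethylsilyloxy)penta-1,3-diene; 16 benzyl 5-(3-benzyloxyphenyl)pent-2-ynoate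
Product: 19 benzyl 3,5-bis(4-benzyloxybenzyl)-6-[2-(3-benzyloxyphenyl)ethyl]-2-hydroxy-4-methoxybenzoate, via cyclohexadiene cycloadduct 17 (not isolated), via aryl silyl ether 18 (not isolated)
Conditions: 8 (3 equiv), neat or 2 M in xylene, sealed tube, Ar, 140 °C; then 1 M HCl, THF, rt
Reagents that add atoms: none
Why: Diene 8 is a vinylogous silyl ketene acetal whose gamma terminus (future C2) is its most nucleophilic carbon and ynoate 16 is most electrophilic at its beta carbon (future C1), so C1–C2 forms first or furthest ahead and the acetal carbon (C5) then bonds to the ynoate alpha carbon (C6), either in one asynchronous (4+2) cycloaddition or by Mukaiyama–Michael addition followed by ring closure. Ring A thus closes by an intermolecular (4+2) union of a four-carbon and a two-carbon unit, the second bond being in the stepwise limit a 6-exo-trig attack of the allenoate alpha carbon on the silyloxycarbenium carbon, and it first appears as cyclohexa-1,4-diene 17. 1,4-Elimination of methanol from 17 (OMe on C5, H on C2) should give arene 18, and the acid wash cleaves the O–Si bond to the C5 phenol of 19, which is hydrogen-bonded to the ester. The closest known reaction type is the Diels–Alder/aromatisation of 1,3-dialkoxy-1-silyloxybutadienes with acetylenic esters to 2-hydroxy-4-alkoxybenzoates; the present pair is more crowded, which is why the reaction is run concentrated, hot and with the diene in excess, an excess that also covers any diene isomer whose C2 substituent points inward and cannot reach the s-cis form. No stereocentre is created in 19, since the two sp3 ring carbons of 17 are flattened on aromatisation, so endo/exo and facial selectivity are irrelevant. The selectivities needed are regiochemical (ester carbon beside the C5 oxygen), secured by the matched push–pull polarisation just described, and chemoselective loss of methanol rather than silanol, secured because the methoxy oxygen is the more basic leaving group and because premature desilylation gives a hemiketal that can only expel methanol as well.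

**Step 10**
Reactants: 19 benzyl 3,5-bis(4-benzyloxybenzyl)-6-[2-(3-benzyloxyphenyl)ethyl]-2-hydroxy-4-methoxybenzoate
Product: 20 2-hydroxy-3,5-bis(4-hydroxybenzyl)-6-[2-(3-hydroxyphenyl)ethyl]-4-methoxybenzoic acid
Conditions: H2 (1 atm), 10% Pd/C, EtOAc–MeOH, rt; filtration, crude acid taken on
Reagents that add atoms: none
Why: Catalytic hydrogenolysis cleaves the three aryl benzyl ethers and the benzyl ester at their O–CH2Ph bonds, whereas the diarylmethane C–C bonds and the arenes are untouched at one atmosphere.

**Step 11**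
Reactants: 20 2-hydroxy-3,5-bis(4-hydroxybenzyl)-6-[2-(3-hydroxyphenyl)ethyl]-4-methoxybenzoic acid
Product: 21 bulbocodin C, 2,4-bis(4-hydroxybenzyl)-5-[2-(3-hydroxyphenyl)ethyl]-3-methoxyphenol
Conditions: degassed DMSO, 120 °C, Ar
Reagents that add atoms: none
Why: Thermal protodecarboxylation of an ortho-hydroxy, para-alkoxy benzoic acid, in which ipso-protonation through the chelated phenol (a beta-keto-acid-like six-membered transition state) is favoured by the electron-rich ring and by relief of strain between the two ortho substituents, as in the ready decarboxylation of 6-alkylresorcylic acids.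

**Compound list**
1 | methyl 3-(4-hydroxyphenyl)propanoate | COC(=O)CCc1ccc(O)cc1 | starting material
2 | methyl 3-(4-benzyloxyphenyl)propanoate | COC(=O)CCc1ccc(OCc2ccccc2)cc1 | intermediate
3 | sodium enolate of methyl 2-(4-benzyloxybenzyl)-5-(4-benzyloxyphenyl)-3-oxopentanoate (not isolated) | [Na+].COC(=O)C(Cc1ccc(OCc2ccccc2)cc1)=C([O-])CCc1ccc(OCc2ccccc2)cc1 | intermediate
4 | methyl 2-(4-benzyloxybenzyl)-5-(4-benzyloxyphenyl)-3-oxopentanoate (racemic) | COC(=O)C(Cc1ccc(OCc2ccccc2)cc1)C(=O)CCc1ccc(OCc2ccccc2)cc1 | intermediate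
5 | methyl 2-(4-benzyloxybenzyl)-5-(4-benzyloxyphenyl)-3,3-dimethoxypentanoate (racemic, not isolated) | COC(=O)C(Cc1ccc(OCc2ccccc2)cc1)C(OC)(OC)CCc1ccc(OCc2ccccc2)cc1 | intermediate
6 | methyl 2-(4-benzyloxybenzyl)-5-(4-benzyloxyphenyl)-3-methoxypent-2-enoate (E/Z mixture) | COC(=O)C(Cc1ccc(OCc2ccccc2)cc1)=C(OC)CCc1ccc(OCc2ccccc2)cc1 | intermediate
7 | lithium dienolate of 6 (not isolated) | [Li+].COC([O-])=C(Cc1ccc(OCc2ccccc2)cc1)C(OC)=CCc1ccc(OCc2ccccc2)cc1 | intermediate
8 | 2-(4-benzyloxybenzyl)-5-(4-benzyloxyphenyl)-1,3-dimethoxy-1-(trimethylsilyloxy)penta-1,3-diene (mixture of double-bond isomers) | COC(O[Si](C)(C)C)=C(Cc1ccc(OCc2ccccc2)cc1)C(OC)=CCc1ccc(OCc2ccccc2)cc1 | intermediate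
9 | 3-(3-hydroxyphenyl)propanoic acid | OC(=O)CCc1cccc(O)c1 | starting material
10 | benzyl 3-(3-benzyloxyphenyl)propanoate | O=C(CCc1cccc(OCc2ccccc2)c1)OCc1ccccc1 | intermediate
11 | diisobutylaluminium hemiacetal of 10, [1-benzyloxy-3-(3-benzyloxyphenyl)propoxy]diisobutylaluminium (racemic, not isolated) | CC(C)C[Al](CC(C)C)OC(CCc1cccc(OCc2ccccc2)c1)OCc1ccccc1 | intermediate
12 | 3-(3-benzyloxyphenyl)propanal | O=CCCc1cccc(OCc2ccccc2)c1 | intermediate
13 | 4-(3-benzyloxyphenyl)but-1-yne | C#CCCc1cccc(OCc2ccccc2)c1 | intermediate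
14 | benzyl chloroformate | O=C(Cl)OCc1ccccc1 | starting material
15 | lithium 4-(3-benzyloxyphenyl)but-1-ynide (not isolated) | [Li]C#CCCc1cccc(OCc2ccccc2)c1 | intermediate
16 | benzyl 5-(3-benzyloxyphenyl)pent-2-ynoate | O=C(OCc1ccccc1)C#CCCc1cccc(OCc2ccccc2)c1 | intermediate
17 | benzyl 3,5-bis(4-benzyloxybenzyl)-2-[2-(3-benzyloxyphenyl)ethyl]-4,6-dimethoxy-6-(trimethylsilyloxy)cyclohexa-1,4-diene-1-carboxylate (diastereomer mixture, not isolated) | COC1(O[Si](C)(C)C)C(Cc2ccc(OCc3ccccc3)cc2)=C(OC)C(Cc2ccc(OCc3ccccc3)cc2)C(CCc2cccc(OCc3ccccc3)c2)=C1C(=O)OCc1ccccc1 | intermediate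
18 | benzyl 3,5-bis(4-benzyloxybenzyl)-6-[2-(3-benzyloxyphenyl)ethyl]-4-methoxy-2-(trimethylsilyloxy)benzoate (not isolated) | COc1c(Cc2ccc(OCc3ccccc3)cc2)c(O[Si](C)(C)C)c(C(=O)OCc2ccccc2)c(CCc2cccc(OCc3ccccc3)c2)c1Cc1ccc(OCc2ccccc2)cc1 | intermediate
19 | benzyl 3,5-bis(4-benzyloxybenzyl)-6-[2-(3-benzyloxyphenyl)ethyl]-2-hydroxy-4-methoxybenzoate | COc1c(Cc2ccc(OCc3ccccc3)cc2)c(O)c(C(=O)OCc2ccccc2)c(CCc2cccc(OCc3ccccc3)c2)c1Cc1ccc(OCc2ccccc2)cc1 | intermediate
20 | 2-hydroxy-3,5-bis(4-hydroxybenzyl)-6-[2-(3-hydroxyphenyl)ethyl]-4-methoxybenzoic acid | COc1c(Cc2ccc(O)cc2)c(O)c(C(=O)O)c(CCc2cccc(O)c2)c1Cc1ccc(O)cc1 | intermediate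
21 | bulbocodin C, 2,4-bis(4-hydroxybenzyl)-5-[2-(3-hydroxyphenyl)ethyl]-3-methoxyphenol | COc1c(Cc2ccc(O)cc2)c(O)cc(CCc2cccc(O)c2)c1Cc1ccc(O)cc1 | target

**Total step count:** 11.
**Longest linear sequence:** 7 steps (steps 1–4 then 9–11; the branch through steps 5–8 is equally long).

**Steps most likely to fail**

Step 9. The crowded cycloaddition may be too slow. Thermal O-to-C silyl migration, protodesilylation of the diene by the released methanol, or polymerisation of the ynoate could then outrun ring formation.

The fallback replaces the alkyne by its more reactive allene isomer. It sets out from 10 (with diene 8) and comes back at 19.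
- Saponification of 10 (LiOH, THF–H2O, then HCl) would give 3-(3-benzyloxyphenyl)propanoic acid F1.
- Oxalyl chloride with cat. DMF would give 3-(3-benzyloxyphenyl)propanoyl chloride F2.
- Et3N together with Ph3P=CHCO2Bn (ketene formation and Wittig olefination) would give racemic benzyl 5-(3-benzyloxyphenyl)penta-2,3-dienoate F3.
- Diene 8 should add across the activated C2=C3 bond of F3 with the same polarity, its gamma terminus bonding to the central allene carbon. This gives benzyl 3,5-bis(4-benzyloxybenzyl)-2-[2-(3-benzyloxyphenyl)ethylidene]-4,6-dimethoxy-6-(trimethylsilyloxy)cyclohex-4-ene-1-carboxylate F4.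
- Loss of methanol, acid-promoted shift of the exocyclic double bond into the ring and desilylation then lead to 19.

Step 4. Deprotonation of the tetrasubstituted enoate may be incomplete, silylation may take place on carbon, and the diene may hydrolyse during isolation.

The fallback postpones the methyl ether and makes a different diene by soft enolisation. It sets out from 4, comes back at 19, and bypasses step 3 as well.
- Keto ester 4 with Me3SiOTf (2.5 equiv) and Et3N in Et2O at 0 °C would give 2-(4-benzyloxybenzyl)-5-(4-benzyloxyphenyl)-1-methoxy-1,3-bis(trimethylsilyloxy)penta-1,3-diene F5, which is more nucleophilic than 8.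
- Heating F5 with 16 should give benzyl 3,5-bis(4-benzyloxybenzyl)-2-[2-(3-benzyloxyphenyl)ethyl]-6-methoxy-4,6-bis(trimethylsilyloxy)cyclohexa-1,4-diene-1-carboxylate F6.
- Loss of methanol and acidic desilylation would give benzyl 3,5-bis(4-benzyloxybenzyl)-6-[2-(3-benzyloxyphenyl)ethyl]-2,4-dihydroxybenzoate F7.
- MeI and K2CO3 in acetone should methylate only the 4-hydroxyl, because the 2-hydroxyl is tied up in the hydrogen bond to the ester. This gives 19.

Step 11. At the temperature needed for loss of CO2, the free 4-hydroxybenzyl groups may ionise toward quinone methides and migrate or be lost. The polyphenol may also oxidise.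

The fallback removes the carboxyl group while all outer phenols are still benzylated. It sets out from 19 and comes back at 21.
- KOH in aqueous ethylene glycol at 120 °C would saponify the hindered ester to 3,5-bis(4-benzyloxybenzyl)-6-[2-(3-benzyloxyphenyl)ethyl]-2-hydroxy-4-methoxybenzoic acid F8.
- F8 should lose CO2 in the same pot and on acidification, as 6-alkylresorcylate esters do. This gives 2,4-bis(4-benzyloxybenzyl)-5-[2-(3-benzyloxyphenyl)ethyl]-3-methoxyphenol F9.
- Hydrogenolysis (H2, Pd/C, EtOAc–MeOH, rt) then gives 21 without any heating of the free polyphenol.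

**Further compounds**
F1 | step 9 | 3-(3-benzyloxyphenyl)propanoic acid | OC(=O)CCc1cccc(OCc2ccccc2)c1
F2 | step 9 | 3-(3-benzyloxyphenyl)propanoyl chloride | ClC(=O)CCc1cccc(OCc2ccccc2)c1
F3 | step 9 | benzyl 5-(3-benzyloxyphenyl)penta-2,3-dienoate (racemic) | O=C(OCc1ccccc1)C=C=CCc1cccc(OCc2ccccc2)c1
F4 | step 9 | benzyl 3,5-bis(4-benzyloxybenzyl)-2-[2-(3-benzyloxyphenyl)ethylidene]-4,6-dimethoxy-6-(trimethylsilyloxy)cyclohex-4-ene-1-carboxylate (isomer mixture) | COC1(O[Si](C)(C)C)C(Cc2ccc(OCc3ccccc3)cc2)=C(OC)C(Cc2ccc(OCc3ccccc3)cc2)C(=CCc2cccc(OCc3ccccc3)c2)C1C(=O)OCc1ccccc1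
F5 | step 4 | 2-(4-benzyloxybenzyl)-5-(4-benzyloxyphenyl)-1-methoxy-1,3-bis(trimethylsilyloxy)penta-1,3-diene (isomer mixture) | COC(O[Si](C)(C)C)=C(Cc1ccc(OCc2ccccc2)cc1)C(O[Si](C)(C)C)=CCc1ccc(OCc2ccccc2)cc1
F6 | step 4 | benzyl 3,5-bis(4-benzyloxybenzyl)-2-[2-(3-benzyloxyphenyl)ethyl]-6-methoxy-4,6-bis(trimethylsilyloxy)cyclohexa-1,4-diene-1-carboxylate (diastereomer mixture) | COC1(O[Si](C)(C)C)C(Cc2ccc(OCc3ccccc3)cc2)=C(O[Si](C)(C)C)C(Cc2ccc(OCc3ccccc3)cc2)C(CCc2cccc(OCc3ccccc3)c2)=C1C(=O)OCc1ccccc1
F7 | step 4 | benzyl 3,5-bis(4-benzyloxybenzyl)-6-[2-(3-benzyloxyphenyl)ethyl]-2,4-dihydroxybenzoate | Oc1c(Cc2ccc(OCc3ccccc3)cc2)c(O)c(C(=O)OCc2ccccc2)c(CCc2cccc(OCc3ccccc3)c2)c1Cc1ccc(OCc2ccccc2)cc1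
F8 | step 11 | 3,5-bis(4-benzyloxybenzyl)-6-[2-(3-benzyloxyphenyl)ethyl]-2-hydroxy-4-methoxybenzoic acid | COc1c(Cc2ccc(OCc3ccccc3)cc2)c(O)c(C(=O)O)c(CCc2cccc(OCc3ccccc3)c2)c1Cc1ccc(OCc2ccccc2)cc1
F9 | step 11 | 2,4-bis(4-benzyloxybenzyl)-5-[2-(3-benzyloxyphenyl)ethyl]-3-methoxyphenol | COc1c(Cc2ccc(OCc3ccccc3)cc2)c(O)cc(CCc2cccc(OCc3ccccc3)c2)c1Cc1ccc(OCc2ccccc2)cc1
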